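The ent-labdane core is disconnected across C4–C5 and C9–C10: ring A (C1–C5, C10) and ring B (C5–C10) of the trans-decalin, with quaternary C4 (equatorial C18 CH2O), the C10 methyl, the C9 side chain and the C8 carbinol, are an all-E C20 chain folded chair–chair. One radical cascade, started by Cp2TiCl at a Sharpless-derived C3–C4 epoxide, closes both rings, relays the single catalyst-set stereocentre (C3) to C4, C5, C9 and C10, and ends at the C8(17) alkene, the later carbinol. The precursor is an epoxy E,E-diene assembled from (S)-citronellol (C13) and a geranyl sulfone, with TBS and PMB ethers on O18 and O15.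

Key step: step 12

Assumption: labdane numbering is used for the acyclic C20 chain and for the decalin alike (C18 = CH2O carbon on C4, C17 = one-carbon substituent on C8, C15 = terminal CH2O); (S)-citronellol and geranyl bromide are taken as purchased.

Step 1
Reactants: 1 (S)-citronellol
Product: 2 (S)-citronellyl 4-methoxybenzyl (PMB) ether
Conditions: NaH, PMBCl, n-Bu4NI (cat.), THF/DMF, 0 °C → rt
Reagents that add atoms: 4-methoxybenzyl chloride, COc1ccc(CCl)cc1
Why: Williamson ether synthesis, in which the sodium alkoxide of the primary alcohol should displace the benzylic chloride while the alkene and the methyl-bearing stereocentre (later C13) are untouched.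

Step 2
Reactants: 2 (S)-citronellyl PMB ether
Product: 3 (2E,6S)-8-(4-methoxybenzyloxy)-2,6-dimethyloct-2-en-1-ol
Conditions: SeO2 (cat.), t-BuOOH, salicylic acid (cat.), CH2Cl2, rt
Reagents that add atoms: tert-butyl hydroperoxide, CC(C)(C)OO (source of the new oxygen, passed on through catalytic SeO2, O=[Se]=O)
Why: Riley-type allylic oxidation (ene reaction, then [2,3]-sigmatropic shift) should hydroxylate the E methyl group of the trisubstituted alkene and so give the E allylic alcohol.

Step 3
Reactants: 3 (2E,6S)-8-(4-methoxybenzyloxy)-2,6-dimethyloct-2-en-1-ol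
Product: 4 (S,E)-8-bromocitronellyl PMB ether
Conditions: CBr4, PPh3, CH2Cl2, 0 °C
Reagents that add atoms: tetrabromomethane, BrC(Br)(Br)Br
Why: Appel reaction, in which bromide should displace the oxyphosphonium group of the primary allylic alcohol by SN2 under neutral conditions that keep the PMB ether and the E alkene.

Step 4
Reactants: 5 geranyl bromide
Product: 6 geranyl phenyl sulfone
Conditions: PhSO2Na, DMF, rt
Reagents that add atoms: sodium benzenesulfinate, [Na+].[O-]S(=O)c1ccccc1
Why: SN2 displacement of the primary allylic bromide by the sulfur of the sulfinate anion in a dipolar aprotic solvent should give the sulfone with the 2E geometry retained.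

Step 5
Reactants: 6 geranyl phenyl sulfone
Product: 7 (2E,6E)-8-hydroxygeranyl phenyl sulfone
Conditions: SeO2 (cat.), t-BuOOH, salicylic acid (cat.), CH2Cl2, rt
Reagents that add atoms: tert-butyl hydroperoxide, CC(C)(C)OO (source of the new oxygen, passed on through catalytic SeO2, O=[Se]=O)
Why: Riley-type allylic oxidation should select the E methyl of the electron-richer 6,7-alkene, because the 2,3-alkene is deactivated by the allylic sulfonyl group.

Step 6
Reactants: 7 (2E,6E)-8-hydroxygeranyl phenyl sulfone
Product: 8 (2E,6E)-8-(tert-butyldimethylsilyloxy)geranyl phenyl sulfone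
Conditions: TBSCl, imidazole, DMF, rt
Reagents that add atoms: tert-butyldimethylsilyl chloride, CC(C)(C)[Si](C)(C)Cl
Why: Imidazole-mediated silylation of the primary allylic alcohol should mask the hydroxyl against the base of step 7 and against the palladium–hydride conditions of step 8.

Step 7
Reactants: 8 (2E,6E)-8-(tert-butyldimethylsilyloxy)geranyl phenyl sulfone; 4 (S,E)-8-bromocitronellyl PMB ether
Product: 10 C20 sulfone (18-OTBS 15-OPMB; epimers at C6), via lithiated sulfone 9 (not isolated)
Conditions: n-BuLi, THF, −78 °C; then 4, −78 → −20 °C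
Reagents that add atoms: none
Why: Alkylation of an α-sulfonyl carbanion, in which the allylic CH2SO2Ph position is deprotonated and the soft anion should attack the primary allylic bromide by SN2 at its α-carbon, joining C6 to C7 without disturbing any alkene geometry.

Step 8
Reactants: 10 C20 sulfone
Product: 11 all-E triene bis-ether (18-OTBS, 15-OPMB)
Conditions: PdCl2(dppp) (cat.), LiBHEt3, THF, 0 °C
Reagents that add atoms: none
Why: Palladium-catalysed reductive desulfonylation of an allylic sulfone, in which zerovalent palladium formed in the flask ionizes the allylic C–S bond and hydride should be delivered to the less substituted allyl terminus (C6), so that the C5=C10 alkene keeps its position and E geometry.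

Step 9
Reactants: 11 all-E triene bis-ether
Product: 12 all-E trienyl allylic alcohol, (2E,6E,10E,14S)-16-(4-methoxybenzyloxy)-2,6,10,14-tetramethylhexadeca-2,6,10-trien-1-ol
Conditions: TBAF, THF, 0 °C → rt
Reagents that add atoms: none
Why: Fluoride-induced Si–O cleavage should free the primary allylic alcohol that the directed epoxidation needs, with the PMB ether inert.

Step 10
Reactants: 12 all-E trienyl allylic alcohol
Product: 13 (2R,3R)-epoxy alcohol, (2R,3R,6E,10E,14S)-2,3-epoxy-16-(4-methoxybenzyloxy)-2,6,10,14-tetramethylhexadeca-6,10-dien-1-ol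
Conditions: Ti(OiPr)4 (cat.), D-(−)-diisopropyl tartrate (cat.), t-BuOOH, 4 Å molecular sieves, CH2Cl2, −20 °C
Reagents that add atoms: tert-butyl hydroperoxide, CC(C)(C)OO
Why: Sharpless asymmetric epoxidation, in which the titanium tartrate complex binds the allylic alcohol and should deliver oxygen only to the adjacent alkene, the D-(−)-tartrate giving the (2R,3R)-epoxide of this E-2-methyl allylic alcohol and thereby setting C3 (R) and, for the time being, C4.

Step 11
Reactants: 13 (2R,3R)-epoxy alcohol
Product: 14 (2R,3R)-epoxy diene TBS ether (18-OTBS, 15-OPMB)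
Conditions: TBSCl, imidazole, CH2Cl2, 0 °C → rt
Reagents that add atoms: tert-butyldimethylsilyl chloride, CC(C)(C)[Si](C)(C)Cl
Why: Mild silylation of the primary hydroxyl should avoid Payne rearrangement and give the epoxide a bulky, non-coordinating C18 substituent for the cascade.

Step 12
Reactants: 14 (2R,3R)-epoxy diene TBS ether
Product: 15 ent-3-hydroxylabd-8(17)-ene 18-TBS 15-PMB bis-ether (3R; 3-OH equatorial and cis to the C10 methyl; H5 trans to the C10 methyl; CH2OTBS equatorial on C4; C9 side chain equatorial; 13S)
Conditions: Cp2TiCl2 (2.5 equiv), Mn dust (8 equiv), degassed THF, rt, slow addition of 14; then 1 M HCl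
Reagents that add atoms: none
Why: Cp2TiCl (trivalent titanium, made from Cp2TiCl2 and Mn) should open the epoxide by single-electron transfer at the more substituted C4–O bond, giving a C3–O–Ti alkoxide and a tertiary C4 radical; the closest known reaction type is the titanocene-mediated radical cyclization of epoxypolyprenes. Ring A should close by 6-endo-trig addition of the C4 radical to C5 of the E C5=C10 alkene, and ring B by 6-endo-trig addition of the resulting tertiary C10 radical to C9 of the E C8=C9 alkene. C5, C10 and C9 follow from the chair–chair folding of the E,E-diene with anti addition across each alkene (trans ring fusion, H5 and H9 axial, C10 methyl axial, C9 side chain equatorial), and the absolute sense of that fold is imposed by C3, whose large O–Ti(Cl)Cp2 group stays equatorial. C4, planar when the C4–C5 bond forms, should be set by the larger CH2OTBS group taking the equatorial site away from the axial C10 methyl, leaving the C19 methyl axial. The tertiary C8 radical is then trapped by a second Cp2TiCl and the resulting alkyl–titanium species (tetravalent titanium) loses a C17 hydrogen, so the cascade ends at the 8(17) exocyclic alkene. The step needs 6-endo over 5-exo closure and one face of the C5=C10 alkene: the first is secured by the trisubstituted alkenes, which make every new radical tertiary, the second by the single epoxide stereocentre at C3.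

Step 13
Reactants: 15 ent-3-hydroxylabd-8(17)-ene bis-ether
Product: 16 3-O-(phenoxythiocarbonyl) derivative of 15
Conditions: PhOC(S)Cl, pyridine, DMAP (cat.), CH2Cl2, rt
Reagents that add atoms: O-phenyl chlorothionoformate, ClC(=S)Oc1ccccc1
Why: DMAP-catalysed acylation of the secondary alcohol should give the thionocarbonate for the Barton–McCombie reaction without forming an alkoxide that could trigger silyl migration from O18.

Step 14
Reactants: 16 3-O-(phenoxythiocarbonyl) derivative
Product: 17 ent-labd-8(17)-ene 18-TBS 15-PMB bis-ether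
Conditions: Bu3SnH, AIBN (cat.), toluene, 100 °C
Reagents that add atoms: none
Why: Barton–McCombie deoxygenation, in which the stannyl radical adds to the thiocarbonyl sulfur, the adduct fragments to a secondary C3 radical and this takes hydrogen from Bu3SnH, should delete the relay stereocentre while the isolated 1,1-disubstituted alkene is left alone.

Step 15
Reactants: 17 ent-labd-8(17)-ene bis-ether
Product: 18 8,17-epoxide (spiro-oxirane at C8, oxygen equatorial and anti to the C10 methyl)
Conditions: mCPBA, CH2Cl2, aq. NaHCO3 buffer, 0 °C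
Reagents that add atoms: 3-chloroperoxybenzoic acid, OOC(=O)c1cccc(Cl)c1
Why: Prilezhaev epoxidation, in which the peracid should approach the exocyclic alkene from the face opposite the axial C10 methyl and so place the oxygen equatorial at C8, which sets C8.

Step 16
Reactants: 18 8,17-epoxide
Product: 19 ent-labdan-8-ol 18-TBS 15-PMB bis-ether (8-OH equatorial, C17 methyl axial and cis to the C10 methyl)
Conditions: LiAlH4, THF, 0 → 50 °C; then H2O, aq. NaOH
Reagents that add atoms: none
Why: Hydride should open the spiro-epoxide by SN2 attack at its unhindered CH2 terminus (C17), so the C8–O bond and its configuration are kept and the tertiary carbinol results.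

Step 17
Reactants: 19 ent-labdan-8-ol bis-ether
Product: 20 ent-labdane-8,18-diol 15-PMB ether
Conditions: TBAF, THF, rt → 50 °C
Reagents that add atoms: none
Why: Fluoride-induced desilylation should free the neopentyl primary C18 alcohol, to which the PMB ether and the tertiary alcohol are inert.

Step 18
Reactants: 20 ent-labdane-8,18-diol 15-PMB ether; 21 angelic acid
Product: 23 8-hydroxy-ent-labdane 18-angelate 15-PMB ether, via mixed anhydride 22 (not isolated)
Conditions: 21, 2,4,6-trichlorobenzoyl chloride, Et3N, toluene, rt; then 20, 80 °C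
Reagents that add atoms: none
Why: Yamaguchi-type mixed-anhydride esterification run without DMAP, in which the primary alcohol should attack the unshielded angeloyl carbonyl thermally, the tertiary C8 hydroxyl does not compete, and the absence of a nucleophilic catalyst keeps the Z alkene from isomerizing to the tiglate.

Step 19
Reactants: 23 18-angelate 15-PMB ether
Product: 24 18-angelate 8,15-diol
Conditions: DDQ, CH2Cl2/pH 7 phosphate buffer, 0 °C → rt
Reagents that add atoms: none
Why: Oxidative PMB cleavage, in which DDQ abstracts hydride from the electron-rich benzylic position and water hydrolyses the oxocarbenium ion, should leave the electron-poor angelate alkene and both alcohols untouched.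

Step 20
Reactants: 24 18-angelate 8,15-diol; 25 Meldrum's acid
Product: 26 target CNP0286290.1
Conditions: toluene, 90 °C
Reagents that add atoms: none
Why: Thermal acylation by Meldrum's acid, in which the unhindered primary C15 alcohol adds to a ring carbonyl and the adduct fragments with loss of acetone, should give the malonic half ester while the tertiary C8 hydroxyl is too hindered to react.

Compound list
1 | (S)-citronellol, (3S)-3,7-dimethyloct-6-en-1-ol | CC(C)=CCC[C@H](C)CCO | starting material
2 | (S)-citronellyl 4-methoxybenzyl (PMB) ether | CC(C)=CCC[C@H](C)CCOCc1ccc(OC)cc1 | intermediate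
3 | (2E,6S)-8-(4-methoxybenzyloxy)-2,6-dimethyloct-2-en-1-ol | OC/C(C)=C/CC[C@H](C)CCOCc1ccc(OC)cc1 | intermediate
4 | (S,E)-8-bromocitronellyl PMB ether, 1-({[(3S,6E)-8-bromo-3,7-dimethyloct-6-en-1-yl]oxy}methyl)-4-methoxybenzene | BrC/C(C)=C/CC[C@H](C)CCOCc1ccc(OC)cc1 | intermediate
5 | geranyl bromide, (2E)-1-bromo-3,7-dimethylocta-2,6-diene | CC(C)=CCC/C(C)=C/CBr | starting material
6 | geranyl phenyl sulfone | CC(C)=CCC/C(C)=C/CS(=O)(=O)c1ccccc1 | intermediate
7 | (2E,6E)-8-hydroxygeranyl phenyl sulfone, (2E,6E)-2,6-dimethyl-8-(phenylsulfonyl)octa-2,6-dien-1-ol | OC/C(C)=C/CC/C(C)=C/CS(=O)(=O)c1ccccc1 | intermediate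
8 | (2E,6E)-8-(tert-butyldimethylsilyloxy)geranyl phenyl sulfone | CC(C)(C)[Si](C)(C)OC/C(C)=C/CC/C(C)=C/CS(=O)(=O)c1ccccc1 | intermediate
9 | α-lithiated sulfone from 8 (formed in the flask) | CC(C)(C)[Si](C)(C)OC/C(C)=C/CC/C(C)=C/C([Li])S(=O)(=O)c1ccccc1 | intermediate
10 | C20 sulfone, all-E, 18-OTBS, 15-OPMB, 13S, both epimers at the sulfonyl carbon C6 | CC(C)(C)[Si](C)(C)OC/C(C)=C/CC/C(C)=C/C(S(=O)(=O)c1ccccc1)C/C(C)=C/CC[C@H](C)CCOCc1ccc(OC)cc1 | intermediate
11 | all-E triene bis-ether, TBS ether of 12 | CC(C)(C)[Si](C)(C)OC/C(C)=C/CC/C(C)=C/CC/C(C)=C/CC[C@H](C)CCOCc1ccc(OC)cc1 | intermediate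
12 | (2E,6E,10E,14S)-16-(4-methoxybenzyloxy)-2,6,10,14-tetramethylhexadeca-2,6,10-trien-1-ol | OC/C(C)=C/CC/C(C)=C/CC/C(C)=C/CC[C@H](C)CCOCc1ccc(OC)cc1 | intermediate
13 | (2R,3R,6E,10E,14S)-2,3-epoxy-16-(4-methoxybenzyloxy)-2,6,10,14-tetramethylhexadeca-6,10-dien-1-ol (chain C2 and C3 = labdane C4 and C3) | OC[C@@]1(C)O[C@@H]1CC/C(C)=C/CC/C(C)=C/CC[C@H](C)CCOCc1ccc(OC)cc1 | intermediate
14 | TBS ether of 13, (2R,3R)-epoxy E,E-diene with 18-OTBS and 15-OPMB | CC(C)(C)[Si](C)(C)OC[C@@]1(C)O[C@@H]1CC/C(C)=C/CC/C(C)=C/CC[C@H](C)CCOCc1ccc(OC)cc1 | intermediate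
15 | ent-3-hydroxylabd-8(17)-ene 18-TBS 15-PMB bis-ether; 3R, 3-OH equatorial and cis to the C10 methyl, trans-decalin, CH2OTBS equatorial on C4, C9 side chain equatorial, 13S | CC(C)(C)[Si](C)(C)OC[C@@]1(C)[C@H](O)CC[C@]2(C)[C@@H]1CCC(=C)[C@H]2CC[C@H](C)CCOCc1ccc(OC)cc1 | intermediate
16 | 3-O-(phenoxythiocarbonyl) derivative of 15 | CC(C)(C)[Si](C)(C)OC[C@@]1(C)[C@H](OC(=S)Oc3ccccc3)CC[C@]2(C)[C@@H]1CCC(=C)[C@H]2CC[C@H](C)CCOCc1ccc(OC)cc1 | intermediate
17 | ent-labd-8(17)-ene 18-TBS 15-PMB bis-ether (ring stereocentres C4, C5, C9, C10 as in 15) | CC(C)(C)[Si](C)(C)OC[C@@]1(C)CCC[C@]2(C)[C@@H]1CCC(=C)[C@H]2CC[C@H](C)CCOCc1ccc(OC)cc1 | intermediate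
18 | 8,17-epoxide of 17, epoxide oxygen equatorial at C8 and anti to the C10 methyl | CC(C)(C)[Si](C)(C)OC[C@@]1(C)CCC[C@]2(C)[C@@H]1CC[C@@]3(CO3)[C@H]2CC[C@H](C)CCOCc1ccc(OC)cc1 | intermediate
19 | ent-labdan-8-ol 18-TBS 15-PMB bis-ether, 8-OH equatorial, C17 methyl axial | CC(C)(C)[Si](C)(C)OC[C@@]1(C)CCC[C@]2(C)[C@@H]1CC[C@](C)(O)[C@H]2CC[C@H](C)CCOCc1ccc(OC)cc1 | intermediate
20 | ent-labdane-8,18-diol 15-PMB ether | OC[C@@]1(C)CCC[C@]2(C)[C@@H]1CC[C@](C)(O)[C@H]2CC[C@H](C)CCOCc1ccc(OC)cc1 | intermediate
21 | angelic acid, (Z)-2-methylbut-2-enoic acid | C/C=C(/C)C(=O)O | starting material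
22 | angelic 2,4,6-trichlorobenzoic mixed anhydride (formed in the flask) | C/C=C(/C)C(=O)OC(=O)c1c(Cl)cc(Cl)cc1Cl | intermediate
23 | 8-hydroxy-ent-labdane 18-angelate 15-PMB ether | C/C=C(/C)C(=O)OC[C@@]1(C)CCC[C@]2(C)[C@@H]1CC[C@](C)(O)[C@H]2CC[C@H](C)CCOCc1ccc(OC)cc1 | intermediate
24 | 18-angelate 8,15-diol | C/C=C(/C)C(=O)OC[C@@]1(C)CCC[C@]2(C)[C@@H]1CC[C@](C)(O)[C@H]2CC[C@H](C)CCO | intermediate
25 | Meldrum's acid, 2,2-dimethyl-1,3-dioxane-4,6-dione | CC1(C)OC(=O)CC(=O)O1 | starting material
26 | CNP0286290.1, (4S,5S,8S,9S,10R,13S)-18-angeloyloxy-8-hydroxy-ent-labdan-15-yl hydrogen malonate | C/C=C(/C)C(=O)OC[C@@]1(C)CCC[C@]2(C)[C@@H]1CC[C@](C)(O)[C@H]2CC[C@H](C)CCOC(=O)CC(=O)O | target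

Total step count: 20 steps.
Longest linear sequence: 17 steps (steps 1–3 or steps 4–6, then steps 7–20).

Steps most likely to fail

1. Step 12. The cascade may stop after ring A, or the planar C4 radical may close with poor control of which C4 substituent ends up equatorial. The fallback changes the mechanism from radical to cationic. It sets out from 14, which is treated with MeAlCl2 in CH2Cl2 at −90 °C. The Lewis-acid-activated epoxide is then opened at C4 with inversion as the C5=C10 alkene attacks, so the CH2OTBS group, which is trans to the chain in the epoxide, is transferred stereospecifically to the equatorial site. The cascade ends by proton loss from the C8 cation, which should give 15 together with its endocyclic alkene isomer, the 7-ene isomer F1. Compound 15 is separated from it on AgNO3-impregnated silica, and the route is rejoined at 15.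

2. Step 18. The Z angelate may isomerize to the E tiglate during acylation, or the neopentyl alcohol may acylate too slowly. The fallback builds the Z alkene on the ester instead of transferring it. It sets out from 20, which is esterified at O18 with 2-[bis(2,2,2-trifluoroethoxy)phosphoryl]propanoic acid (DCC, DMAP, CH2Cl2) to give the phosphonopropionate ester F2. Still–Gennari olefination of this ester with acetaldehyde (KN(SiMe3)2, 18-crown-6, THF, −78 °C) should then form the Z-trisubstituted ester, and the route is rejoined at 23.

3. Step 15. The peracid may show poor facial selectivity at the exocyclic alkene, or the spiro-epoxide may rearrange under acid before it is reduced. The fallback replaces epoxidation and hydride opening by a radical Markovnikov hydration. It sets out from 17, which is subjected to Mukaiyama hydration (Co(acac)2, PhSiH3, O2, i-PrOH, rt). Hydrogen-atom transfer to C17 gives the tertiary C8 radical, and oxygen should be taken up on the face away from the axial C10 methyl. This comes back to the route at 19 and makes no new compound (F0).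

Further compounds
F1 | step 12 | 7-ene isomer of 15, ent-3-hydroxylabd-7-ene 18-TBS 15-PMB bis-ether | CC(C)(C)[Si](C)(C)OC[C@@]1(C)[C@H](O)CC[C@]2(C)[C@@H]1CC=C(C)[C@H]2CC[C@H](C)CCOCc1ccc(OC)cc1
F2 | step 18 | 18-O-{2-[bis(2,2,2-trifluoroethoxy)phosphoryl]propanoyl} derivative of 20 (both epimers at the phosphonate carbon) | CC(C(=O)OC[C@@]1(C)CCC[C@]2(C)[C@@H]1CC[C@](C)(O)[C@H]2CC[C@H](C)CCOCc1ccc(OC)cc1)P(=O)(OCC(F)(F)F)OCC(F)(F)F
F0 | step 15 | none | none
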